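**Retrosynthetic overview**
1. The usual ring-closing allylation at C6–C7 with lactonisation is not used; the lactone is made first and used as the nucleophile.
2. Target ⇐ desilylation and acetylation ⇐ ten-membered ring closed last at C3–C4 by Ni/Cr alkenyl iodide–aldehyde coupling of a seco-aldehyde.
3. Seco-aldehyde ⇐ C7–C8 fragment union: CrCl2-mediated γ-allylation of a (Z)-enal by a 3-(bromomethyl)butenolide, which sets C7 and C8 and unveils the exo-methylene lactone in one step.
4. Butenolide ⇐ ring-closing metathesis of a 2-(bromomethyl)acrylate of a resolved (R)-dienol; enal ⇐ alkenyllithium plus Weinreb amide, then CBS reduction (C1).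
5. Both (Z)-trisubstituted alkenes ⇐ Red-Al/I2 on propargylic alcohols; ring order: butenolide (the later γ-lactone) first, ten-membered carbocycle last.

Assumption: atom labels follow a germacrane skeleton (C6 lactone carbinol, C7 ring-fusion carbon, C8 angelate carbinol, C3 acetate carbinol, C1 free carbinol, C15 the CH2OH on C4, C14 the methyl on C10, C11–C13 the methylene-lactone carbons); in these labels the target is 1S,3S,6S,7S,8R,4Z,9Z and the side-chain ester is the (Z)-2-methylbut-2-enoate (angelate).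

**Route**

Step 1
Reactants: 1 tert-butyldimethyl(prop-2-yn-1-yloxy)silane; 2 (E)-but-2-enal
Product: 4 rac-(5E)-1-[(tert-butyldimethylsilyl)oxy]hept-5-en-2-yn-4-ol, via lithium acetylide 3 (not isolated)
Conditions: n-BuLi, THF, −78 °C; then 2, −78 → −20 °C; H2O
Reagents that add atoms: none
Why: 1,2-addition of a lithium acetylide to an enal; the new carbinol (C6) is racemic here and is resolved in step 2.

Step 2
Reactants: 4 rac-(5E)-1-[(tert-butyldimethylsilyl)oxy]hept-5-en-2-yn-4-ol
Product: 5 (4R,5E)-1-[(tert-butyldimethylsilyl)oxy]hept-5-en-2-yn-4-ol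
Conditions: Ti(OiPr)4 (10 mol %), D-(−)-diisopropyl tartrate (14 mol %), t-BuOOH (0.6 equiv), 4 Å sieves, CH2Cl2, −20 °C, stopped near 55% conversion
Reagents that add atoms: none
Why: Sharpless kinetic resolution: with the D-(−)-tartrate the (S)-carbinol is epoxidised at its propenyl group much faster, so (R)-5 is recovered in high ee and C6 is set.

Step 3
Reactants: 5 (4R,5E)-1-[(tert-butyldimethylsilyl)oxy]hept-5-en-2-yn-4-ol
Product: 7 (2Z,4R,5E)-1-[(tert-butyldimethylsilyl)oxy]-2-iodohepta-2,5-dien-4-ol, via cyclic vinylalanate 6 (not isolated)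
Conditions: NaAlH2(OCH2CH2OMe)2 (Red-Al), THF, 0 °C → rt; then I2, −78 → 0 °C
Reagents that add atoms: iodine, II
Why: hydroxyl-directed trans-hydroalumination of the propargylic alcohol puts Al on the distal alkyne carbon (C4) cis to C6 in a five-membered alanate, and iododealumination with retention fixes the C4=C5 geometry (iodine sits where C3 is attached later); the silyl-ether side cannot direct and the propenyl group is inert.

Step 4
Reactants: 7 (2Z,4R,5E)-1-[(tert-butyldimethylsilyl)oxy]-2-iodohepta-2,5-dien-4-ol; 8 2-(bromomethyl)prop-2-enoic acid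
Product: 9 (2Z,4R,5E)-1-[(tert-butyldimethylsilyl)oxy]-2-iodohepta-2,5-dien-4-yl 2-(bromomethyl)prop-2-enoate
Conditions: DCC, DMAP (5 mol %), CH2Cl2, −20 → 0 °C
Reagents that add atoms: none
Why: Steglich esterification acylates oxygen only, so C6 is untouched; low temperature and catalytic DMAP spare the allylic bromide.

Step 5
Reactants: 9 (2Z,4R,5E)-1-[(tert-butyldimethylsilyl)oxy]-2-iodohepta-2,5-dien-4-yl 2-(bromomethyl)prop-2-enoate
Product: 10 (5R)-3-(bromomethyl)-5-[(1Z)-3-[(tert-butyldimethylsilyl)oxy]-2-iodoprop-1-en-1-yl]furan-2(5H)-one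
Conditions: second-generation Grubbs catalyst RuCl2(=CHPh)(H2IMes)(PCy3) (5 mol %), CH2Cl2 (5 mM), 40 °C, argon sparge
Reagents that add atoms: none
Why: ring-closing metathesis between the propenyl group and the acrylate closes the butenolide with loss of propene; the trisubstituted iodoalkene does not engage the ruthenium carbene.

Step 6
Reactants: 11 but-2-yn-1-ol
Product: 13 (2Z)-3-iodobut-2-en-1-ol, via cyclic vinylalanate 12 (not isolated)
Conditions: NaAlH2(OCH2CH2OMe)2 (Red-Al), THF, 0 °C → rt; then I2, −78 → 0 °C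
Reagents that add atoms: iodine, II
Why: the same directed trans-hydroalumination–iodination puts iodine on C10 cis to C8, which fixes the future C9=C10 geometry.

Step 7
Reactants: 13 (2Z)-3-iodobut-2-en-1-ol
Product: 14 triethyl{[(2Z)-3-iodobut-2-en-1-yl]oxy}silane
Conditions: Et3SiCl, imidazole, CH2Cl2, 0 °C
Reagents that add atoms: chlorotriethylsilane, CC[Si](Cl)(CC)CC
Why: silylation of the primary alcohol; the triethylsilyl ether survives the next four steps and is later oxidised directly to the aldehyde.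

Step 8
Reactants: 15 methyl 3,3-dimethoxypropanoate
Product: 16 N,3,3-trimethoxy-N-methylpropanamide
Conditions: MeNH(OMe)·HCl, i-PrMgCl, THF, −20 °C
Reagents that add atoms: N,O-dimethylhydroxylamine hydrochloride, CNOC.Cl
Why: Weinreb amide formation by aminolysis of the ester with the magnesium amide; the acetal is inert to base.

Step 9
Reactants: 14 triethyl{[(2Z)-3-iodobut-2-en-1-yl]oxy}silane; 16 N,3,3-trimethoxy-N-methylpropanamide
Product: 18 (4Z)-1,1-dimethoxy-4-methyl-6-[(triethylsilyl)oxy]hex-4-en-3-one, via alkenyllithium 17 (not isolated)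
Conditions: t-BuLi (2.1 equiv), Et2O, −78 °C; then 16, −78 → −40 °C; aq. NH4Cl
Reagents that add atoms: none
Why: iodine–lithium exchange with retention of alkene geometry followed by Weinreb ketone synthesis (the chelated tetrahedral adduct prevents over-addition); ether at −78 °C suppresses 1,4 O→C silyl migration.

Step 10
Reactants: 18 (4Z)-1,1-dimethoxy-4-methyl-6-[(triethylsilyl)oxy]hex-4-en-3-one
Product: 19 (3S,4Z)-1,1-dimethoxy-4-methyl-6-[(triethylsilyl)oxy]hex-4-en-3-ol
Conditions: (R)-2-methyl-CBS-oxazaborolidine (0.3 equiv), catecholborane, toluene, −78 °C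
Reagents that add atoms: none
Why: Corey–Bakshi–Shibata reduction with the α-methylalkenyl group as the large substituent; the (R)-catalyst gives the (S)-allylic alcohol, which sets C1.

Step 11
Reactants: 19 (3S,4Z)-1,1-dimethoxy-4-methyl-6-[(triethylsilyl)oxy]hex-4-en-3-ol
Product: 20 (3S,4Z)-3-[(tert-butyldimethylsilyl)oxy]-1,1-dimethoxy-4-methyl-6-[(triethylsilyl)oxy]hex-4-ene
Conditions: t-BuMe2SiCl, imidazole, DMF, rt
Reagents that add atoms: tert-butylchlorodimethylsilane, CC(C)(C)[Si](C)(C)Cl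
Why: silylation of the secondary allylic alcohol under base, which leaves the acetal and the triethylsilyl ether alone.

Step 12
Reactants: 20 (3S,4Z)-3-[(tert-butyldimethylsilyl)oxy]-1,1-dimethoxy-4-methyl-6-[(triethylsilyl)oxy]hex-4-ene
Product: 21 (2Z,4S)-4-[(tert-butyldimethylsilyl)oxy]-6,6-dimethoxy-3-methylhex-2-enal
Conditions: (COCl)2, DMSO, CH2Cl2, −78 → −40 °C; then Et3N, → 0 °C
Reagents that add atoms: none
Why: Swern oxidation in which the chlorosulfonium salt exchanges silicon for sulfur at the primary triethylsilyl ether, so the enal forms without a separate deprotection; the secondary silyl ether and acetal are untouched and the β,β-disubstituted (Z)-enal keeps its geometry.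

Step 13
Reactants: 10 (5R)-3-(bromomethyl)-5-[(1Z)-3-[(tert-butyldimethylsilyl)oxy]-2-iodoprop-1-en-1-yl]furan-2(5H)-one; 21 (2Z,4S)-4-[(tert-butyldimethylsilyl)oxy]-6,6-dimethoxy-3-methylhex-2-enal
Product: 23 (4S,5R)-4-[(1R,2Z,4S)-4-[(tert-butyldimethylsilyl)oxy]-1-hydroxy-6,6-dimethoxy-3-methylhex-2-en-1-yl]-5-[(1Z)-3-[(tert-butyldimethylsilyl)oxy]-2-iodoprop-1-en-1-yl]-3-methylideneoxolan-2-one, via allylchromium dichloride 22 (not isolated)
Conditions: CrCl2 (4 equiv), THF, 0 °C → rt; 21 (1.2 equiv)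
Reagents that add atoms: none
Why: Nozaki–Hiyama chromium Barbier allylation at the γ-carbon (C7) through a six-membered chair, known for the parent 3-(bromomethyl)butenolide: the enal adds anti to the C6 substituent (trans lactone, C7) and, with the ring-locked E-type allyl geometry and the enal substituent equatorial, the C8 hydroxyl is set syn to C11 (8R), while the alkenyl iodide is inert to CrCl2 without nickel.

Step 14
Reactants: 23 (C8 alcohol from step 13); 24 (2Z)-2-methylbut-2-enoic acid (angelic acid)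
Product: 25 (1R,2Z,4S)-4-[(tert-butyldimethylsilyl)oxy]-6,6-dimethoxy-3-methyl-1-[(2R,3S)-2-[(1Z)-3-[(tert-butyldimethylsilyl)oxy]-2-iodoprop-1-en-1-yl]-4-methylidene-5-oxooxolan-3-yl]hex-2-en-1-yl (2Z)-2-methylbut-2-enoate
Conditions: 24, 2,4,6-trichlorobenzoyl chloride, Et3N, toluene, rt; then 23, 75 °C (no DMAP)
Reagents that add atoms: none
Why: Yamaguchi-type mixed-anhydride acylation without nucleophilic catalyst transfers the angeloyl group without Z→E isomerisation to the tiglate; C8 is acylated with retention.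

Step 15
Reactants: 25 (C8 angelate dimethyl acetal)
Product: 26 (1R,2Z,4S)-4-[(tert-butyldimethylsilyl)oxy]-3-methyl-6-oxo-1-[(2R,3S)-2-[(1Z)-3-[(tert-butyldimethylsilyl)oxy]-2-iodoprop-1-en-1-yl]-4-methylidene-5-oxooxolan-3-yl]hex-2-en-1-yl (2Z)-2-methylbut-2-enoate
Conditions: In(OTf)3 (2 mol %), acetone/H2O 20:1, rt
Reagents that add atoms: water, O
Why: mild Lewis-acid-catalysed acetal hydrolysis that leaves the allylic silyl ethers, the esters and the methylene lactone intact.

Step 16
Reactants: 26 (seco-aldehyde)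
Product: 28 (3aS,4R,5Z,7S,9S,10Z,11aS)-7-[(tert-butyldimethylsilyl)oxy]-10-{[(tert-butyldimethylsilyl)oxy]methyl}-9-hydroxy-6-methyl-3-methylidene-2-oxo-2,3,3a,4,7,8,9,11a-octahydrocyclodeca[b]furan-4-yl (2Z)-2-methylbut-2-enoate, via alkenylchromium dichloride 27 (not isolated)
Conditions: CrCl2 (12 equiv), NiCl2 (0.1 equiv), degassed DMSO, slow addition to 2 mM, rt
Reagents that add atoms: none
Why: Nozaki–Hiyama–Kishi alkenyl iodide–aldehyde coupling closes the low-strain (Z,Z)-cyclodeca-1,6-diene with retention of the C4=C5 geometry; C3 is set by substrate control, because in the chair-like C1–C3 bridge a cis O1/O3 pair suffers either double allylic 1,2-strain (diequatorial) or a 1,3-diaxial clash, so the trans (3S) carbinol should predominate.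

Step 17
Reactants: 28 (macrocyclic C3 alcohol)
Product: 29 (3aS,4R,5Z,7S,9S,10Z,11aS)-9-acetoxy-7-[(tert-butyldimethylsilyl)oxy]-10-{[(tert-butyldimethylsilyl)oxy]methyl}-6-methyl-3-methylidene-2-oxo-2,3,3a,4,7,8,9,11a-octahydrocyclodeca[b]furan-4-yl (2Z)-2-methylbut-2-enoate
Conditions: Ac2O, pyridine, DMAP (cat.), CH2Cl2, 0 °C → rt
Reagents that add atoms: acetic anhydride, CC(=O)OC(C)=O
Why: acetylation of the only free hydroxyl (C3), so no O1/O3 differentiation is needed.

Step 18
Reactants: 29 (bis-silyl ether acetate)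
Product: 30 (3aS,4R,5Z,7S,9S,10Z,11aS)-9-acetoxy-7-hydroxy-10-(hydroxymethyl)-6-methyl-3-methylidene-2-oxo-2,3,3a,4,7,8,9,11a-octahydrocyclodeca[b]furan-4-yl (2Z)-2-methylbut-2-enoate (target)
Conditions: HF·pyridine, pyridine, THF, 0 °C → rt
Reagents that add atoms: none
Why: buffered fluoride desilylation removes both silyl ethers under mildly acidic conditions that do not promote acetate migration or attack the methylene lactone.

**Compound list**
1 | tert-butyldimethyl(prop-2-yn-1-yloxy)silane | C#CCO[Si](C)(C)C(C)(C)C | starting material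
2 | (E)-but-2-enal | C/C=C/C=O | starting material
3 | lithium acetylide of 1 (formed in situ) | [Li]C#CCO[Si](C)(C)C(C)(C)C | intermediate
4 | rac-(5E)-1-[(tert-butyldimethylsilyl)oxy]hept-5-en-2-yn-4-ol | C/C=C/C(O)C#CCO[Si](C)(C)C(C)(C)C | intermediate
5 | (4R,5E)-1-[(tert-butyldimethylsilyl)oxy]hept-5-en-2-yn-4-ol | C/C=C/[C@@H](O)C#CCO[Si](C)(C)C(C)(C)C | intermediate
6 | cyclic sodium vinylalanate from 5 (five-membered C6–O–Al–C4=C5 ring; formed in situ) | [Na+].C/C=C/[C@H]1O[Al-](OCCOC)(OCCOC)C(CO[Si](C)(C)C(C)(C)C)=C1 | intermediate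
7 | (2Z,4R,5E)-1-[(tert-butyldimethylsilyl)oxy]-2-iodohepta-2,5-dien-4-ol | C/C=C/[C@@H](O)/C=C(/CO[Si](C)(C)C(C)(C)C)I | intermediate
8 | 2-(bromomethyl)prop-2-enoic acid | C=C(CBr)C(=O)O | starting material
9 | (2Z,4R,5E)-1-[(tert-butyldimethylsilyl)oxy]-2-iodohepta-2,5-dien-4-yl 2-(bromomethyl)prop-2-enoate | C=C(CBr)C(=O)O[C@H](/C=C/C)/C=C(/CO[Si](C)(C)C(C)(C)C)I | intermediate
10 | (5R)-3-(bromomethyl)-5-[(1Z)-3-[(tert-butyldimethylsilyl)oxy]-2-iodoprop-1-en-1-yl]furan-2(5H)-one | O=C1O[C@H](C=C1CBr)/C=C(/CO[Si](C)(C)C(C)(C)C)I | intermediate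
11 | but-2-yn-1-ol | CC#CCO | starting material
12 | cyclic sodium vinylalanate from 11 (formed in situ) | [Na+].CC1=CCO[Al-]1(OCCOC)OCCOC | intermediate
13 | (2Z)-3-iodobut-2-en-1-ol | C/C(I)=C/CO | intermediate
14 | triethyl{[(2Z)-3-iodobut-2-en-1-yl]oxy}silane | C/C(I)=C/CO[Si](CC)(CC)CC | intermediate
15 | methyl 3,3-dimethoxypropanoate | COC(OC)CC(=O)OC | starting material
16 | N,3,3-trimethoxy-N-methylpropanamide | COC(OC)CC(=O)N(C)OC | intermediate
17 | [(2E)-4-[(triethylsilyl)oxy]but-2-en-2-yl]lithium (formed in situ) | C/C([Li])=C/CO[Si](CC)(CC)CC | intermediate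
18 | (4Z)-1,1-dimethoxy-4-methyl-6-[(triethylsilyl)oxy]hex-4-en-3-one | COC(OC)CC(=O)/C(C)=C\CO[Si](CC)(CC)CC | intermediate
19 | (3S,4Z)-1,1-dimethoxy-4-methyl-6-[(triethylsilyl)oxy]hex-4-en-3-ol | COC(OC)C[C@H](O)/C(C)=C\CO[Si](CC)(CC)CC | intermediate
20 | (3S,4Z)-3-[(tert-butyldimethylsilyl)oxy]-1,1-dimethoxy-4-methyl-6-[(triethylsilyl)oxy]hex-4-ene | COC(OC)C[C@H](O[Si](C)(C)C(C)(C)C)/C(C)=C\CO[Si](CC)(CC)CC | intermediate
21 | (2Z,4S)-4-[(tert-butyldimethylsilyl)oxy]-6,6-dimethoxy-3-methylhex-2-enal | COC(OC)C[C@H](O[Si](C)(C)C(C)(C)C)/C(C)=C\C=O | intermediate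
22 | allylchromium dichloride from 10 (trivalent chromium; formed in situ) | O=C1O[C@H](C=C1C[Cr](Cl)Cl)/C=C(/CO[Si](C)(C)C(C)(C)C)I | intermediate
23 | (4S,5R)-4-[(1R,2Z,4S)-4-[(tert-butyldimethylsilyl)oxy]-1-hydroxy-6,6-dimethoxy-3-methylhex-2-en-1-yl]-5-[(1Z)-3-[(tert-butyldimethylsilyl)oxy]-2-iodoprop-1-en-1-yl]-3-methylideneoxolan-2-one | C=C1C(=O)O[C@@H](/C=C(/CO[Si](C)(C)C(C)(C)C)I)[C@@H]1[C@H](O)/C=C(C)\[C@@H](O[Si](C)(C)C(C)(C)C)CC(OC)OC | intermediate
24 | (2Z)-2-methylbut-2-enoic acid (angelic acid) | C/C=C(/C)C(=O)O | starting material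
25 | C8 angelate of 23 (dimethyl acetal) | C=C1C(=O)O[C@@H](/C=C(/CO[Si](C)(C)C(C)(C)C)I)[C@@H]1[C@H](OC(=O)/C(C)=C\C)/C=C(C)\[C@@H](O[Si](C)(C)C(C)(C)C)CC(OC)OC | intermediate
26 | seco-aldehyde (C3 aldehyde; C4 iodide) | C=C1C(=O)O[C@@H](/C=C(/CO[Si](C)(C)C(C)(C)C)I)[C@@H]1[C@H](OC(=O)/C(C)=C\C)/C=C(C)\[C@@H](O[Si](C)(C)C(C)(C)C)CC=O | intermediate
27 | alkenylchromium dichloride from 26 (trivalent chromium; formed in situ) | C=C1C(=O)O[C@@H](/C=C(/CO[Si](C)(C)C(C)(C)C)[Cr](Cl)Cl)[C@@H]1[C@H](OC(=O)/C(C)=C\C)/C=C(C)\[C@@H](O[Si](C)(C)C(C)(C)C)CC=O | intermediate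
28 | macrocyclic (3S)-alcohol with silyl ethers at O1 and O15 | C=C1C(=O)O[C@H]2/C=C(/CO[Si](C)(C)C(C)(C)C)[C@@H](O)C[C@H](O[Si](C)(C)C(C)(C)C)/C(C)=C\[C@@H](OC(=O)/C(C)=C\C)[C@H]12 | intermediate
29 | macrocyclic C3 acetate with silyl ethers at O1 and O15 | C=C1C(=O)O[C@H]2/C=C(/CO[Si](C)(C)C(C)(C)C)[C@@H](OC(C)=O)C[C@H](O[Si](C)(C)C(C)(C)C)/C(C)=C\[C@@H](OC(=O)/C(C)=C\C)[C@H]12 | intermediate
30 | CNP0153210.4 | C=C1C(=O)O[C@H]2/C=C(/CO)[C@@H](OC(C)=O)C[C@H](O)/C(C)=C\[C@@H](OC(=O)/C(C)=C\C)[C@H]12 | target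

**Totals**
Total step count: 18. Longest linear sequence: 12 steps (from 11 through steps 6, 7, 9, 10, 11, 12 and 13–18); the butenolide branch is 5 steps and the Weinreb amide 1 step.

**Steps most likely to fail, with fallbacks**

Step 13 (fragment-coupling γ-allylation). Risks are α- versus γ-attack, weak facial control by the C6 substituent, and lactone migration to O8 on the chromium alkoxide. The fallback sets out from 10 and comes back at 23: bromide 10 is treated with HSiCl3, CuCl (cat.) and i-Pr2NEt in Et2O to give the allyltrichlorosilane F1, which is added without purification to enal 21 in DMF at 0 °C. This replaces the redox-active chromium Barbier reaction by a Lewis-base-promoted allylsilane addition through a tighter hexacoordinate silicate chair; it has the same E-type geometry and anti approach, so it gives 23 after aqueous work-up.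

Step 14 (angeloylation). Risks are isomerisation to the tiglate and base-induced lactone migration to O8 on heating. The fallback sets out from 23 and comes back at 25, and builds the angelate double bond on the substrate instead of transferring it. The commercial ethyl ester of the Still–Gennari propionate reagent is hydrolysed with Me3SnOH to 2-[bis(2,2,2-trifluoroethoxy)phosphoryl]propanoic acid F2. This acid acylates 23 at 0 °C (DIC, DMAP cat.) to give the phosphonate ester F3. Treatment with KN(SiMe3)2 and 18-crown-6 in THF at −78 °C, then acetaldehyde, gives the (Z)-2-methylbut-2-enoate 25 by Still–Gennari olefination.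

Step 16 (ring closure and C3 configuration). The C3 selectivity rests on a conformational argument and may be low or reversed. The fallback sets out from 26 and comes back at 28, and moves C3 control from the C–C bond formation to a reagent-controlled reduction. The ring is closed under the same Ni/Cr conditions without regard to selectivity, giving 28 together with the C3-epimeric alcohol F4. The mixture is oxidised with Dess–Martin periodinane to the macrocyclic enone F5. Reduction with (R)-2-methyl-CBS-oxazaborolidine and catecholborane at −78 °C (alkenyl C4 as the large group) then gives the (3S)-alcohol 28.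

**Further compounds**
F1 | step 13 | (5R)-5-[(1Z)-3-[(tert-butyldimethylsilyl)oxy]-2-iodoprop-1-en-1-yl]-3-[(trichlorosilyl)methyl]furan-2(5H)-one | O=C1O[C@H](C=C1C[Si](Cl)(Cl)Cl)/C=C(/CO[Si](C)(C)C(C)(C)C)I
F2 | step 14 | 2-[bis(2,2,2-trifluoroethoxy)phosphoryl]propanoic acid | CC(C(=O)O)P(=O)(OCC(F)(F)F)OCC(F)(F)F
F3 | step 14 | C8 2-[bis(2,2,2-trifluoroethoxy)phosphoryl]propanoate of 23 | C=C1C(=O)O[C@@H](/C=C(/CO[Si](C)(C)C(C)(C)C)I)[C@@H]1[C@H](OC(=O)C(C)P(=O)(OCC(F)(F)F)OCC(F)(F)F)/C=C(C)\[C@@H](O[Si](C)(C)C(C)(C)C)CC(OC)OC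
F4 | step 16 | (3R)-epimer of macrocyclic alcohol 28 | C=C1C(=O)O[C@H]2/C=C(/CO[Si](C)(C)C(C)(C)C)[C@H](O)C[C@H](O[Si](C)(C)C(C)(C)C)/C(C)=C\[C@@H](OC(=O)/C(C)=C\C)[C@H]12
F5 | step 16 | macrocyclic C3 ketone (enone) corresponding to 28 | C=C1C(=O)O[C@H]2/C=C(/CO[Si](C)(C)C(C)(C)C)C(=O)C[C@H](O[Si](C)(C)C(C)(C)C)/C(C)=C\[C@@H](OC(=O)/C(C)=C\C)[C@H]12
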